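Slowness is what I look at first: in the autumn run the product gains 0.0280 M over the last 2.40 h, while the charge less the product still stands at 0.542 M.

the same everywhere: substrate 0.800 M
- autumn: free catalyst 0.0160 M
- dawn: free catalyst 0.0160 M; product 0.400 M
- summer: free catalyst 0.0240 M
- spring: free catalyst 0.0390 M; time 5.0 h

| run | time / h | [product] / M |
|---|---|---|
| autumn run | 0.20 | 0.042 |
| autumn run | 0.38 | 0.077 |
| autumn run | 0.72 | 0.129 |
| autumn run | 1.4 | 0.184 |
| autumn run | 2.6 | 0.230 |
| autumn run | 5.0 | 0.258 |
| dawn run | 0.20 | 0.424 |
| dawn run | 0.38 | 0.453 |
| dawn run | 0.72 | 0.479 |
| dawn run | 1.4 | 0.511 |
| dawn run | 2.6 | 0.543 |
| dawn run | 5.0 | 0.563 |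
| summer run | 0.20 | 0.065 |
| summer run | 0.38 | 0.113 |
| summer run | 0.72 | 0.168 |
| summer run | 1.4 | 0.252 |
| summer run | 2.6 | 0.300 |
| summer run | 5.0 | 0.328 |

(standard deviation of a reading: 0.004 M)

* reaction order in [free catalyst] at the outset, round the charge of the autumn run, defined at two percent of the substrate turned into product
* product in the spring run at 5.0 h, as a share of the substrate charged
* which of these the readings show (the product kills the catalyst / the loaded catalyst dies / two substrates go astray together / the catalyst dies by itself)

- Overall: substrate -> product, with free catalyst as catalyst.
- Constant volume, constant temperature.
- Readings of a species count what is bound in complexes too.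
- An order is taken over about fifteen percent of the charge, up and down.

I put the clocks of the autumn run in order, fastest first. The first reading gives one turnover per catalyst in 0.0762 h. Next comes the catalyst: rate over c(substrate), taken from the first interval to the last, decays at 0.676 /h, a read life of 1.48 h. At its first pace the substrate charge of the autumn run lasts 3.81 h, which is longer than that life, so the autumn flask slows with substrate left.

The dawn run, with product present from the start, reads 0.659 /h, about the same decay, so I see no sign that product kills the catalyst.

Dividing the rate of product by the rate of catalyst loss removes time, and what remains is the life count (turnover number): product made by the last reading per catalyst charged, 16.1 in the autumn run. The summer run gives 13.7 and the dawn run 10.2. These counts differ, but the dawn run starts with product in the flask, so the difference does not tell me whether the catalyst dies per turnover or by itself.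

The early readings of the summer and autumn runs give an order of 1.08 in free catalyst. From the autumn and summer runs the count changes with product at a slope of −35.1 /M. Carrying that line to the spring charge, I get 0.415 M, or 51.8 %.

The forecast says order 1, 54 % and the catalyst dies by itself, which is more product than my line: “Catalyst lifetime is fixed, independent of turnover”.

The flask gives order 1.0, 49.6 % and the catalyst dies by itself.

    free catalyst + substrate ⇌ catalyst-substrate complex, settled at all times (0.7420 /M)
    catalyst-substrate complex ⇌ product + free catalyst (40.68 /h, 22.36 /M/h)
    free catalyst → spent catalyst (0.9864 /h)

The spring flask makes 10.2 turnovers per catalyst by 5.0 h, fewer than the 16.1 of the autumn run. The simulated spring run without the turning of free catalyst into spent catalyst shows what that death costs: 7.2 percentage points of product share. That run stands at 56.9 %, a count of 11.7 turnovers per catalyst.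

(The runs were generated by integration for an exercise; scatter was added.)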